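## The problem

Compound 13 is 2,3,4,6-tetrabromo-1H-indole. It is a planar, achiral bicycle: a benzene ring (C3a, C4, C5, C6, C7, C7a) fused through C3a–C7a to a pyrrole ring (N1, C2, C3), with bromine on C2, C3, C4 and C6 and hydrogen only on N1, C5 and C7. There is no stereocenter, so the whole task is positional.

The two pyrrole bromines are the easy ones, because C3 and then C2 of an indole take electrophilic bromine readily. An N–H 2,3-dibromoindole is, however, sensitive to acid, light and excess oxidant, so these bromines belong at the end.

The benzenoid bromines are the hard ones. C4 and C6 are both meta to the nitrogen-bearing C7a, whereas nitrogen steers electrophiles to C5 and C7 in an indoline or anilide, and in an indole the pyrrole ring reacts first. The 4,6-pattern therefore cannot be written onto a preformed bicycle by direct bromination, and C4 is in addition the peri position next to C3. Once aryl bromides are present, zerovalent palladium, organolithium reagents and dissolving metals are excluded.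

What opens the problem is a mapping. The benzene carbons C7a (N), C7 (H), C6 (Br) and C5 (H) carry exactly the substituents of C3, C4, C5 and C6 of 5-bromopyridazin-3-amine (1). The remaining atoms C3a, C4, C3 and C2 are a but-3-ynyl chain hung on that nitrogen. A diazine-to-benzene ring transformation thus fixes the C6 bromine and both ring hydrogens by connectivity and leaves only C4 to be marked, which a silyl group on the alkyne terminus can do.

## Retrosynthesis

**13 ⇒ 10 (C2–Br, C3–Br and C4–Br).** All three bonds are cut at once, the C4–Br bond being traced back to a C4–Si bond in 6-bromo-4-(trimethylsilyl)-1H-indole (10). The silicon-for-bromine exchange is deliberately placed at the indole stage and not on the indoline carbamate 7. In 7 the carbon para to nitrogen is C5, while C4 is meta to it, so an electrophile would have to choose silicon against the directing effect of nitrogen. In the indole, C4 is conjugated with N1 through C2=C3–C3a, as C6 is, and the silyl group, the peri strain against a C3 bromine and the flanked position of C5 all point the third bromine to C4. The precursor is simpler by three C–Br bonds. The forward step must consume two equivalents of a mild bromine source at C3 and C2 and one equivalent of Br2 at C4, with no attack at C5 or C7.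

**10 ⇒ 9 (C2=C3 unsaturation).** No skeletal bond is cut; the indole is taken back to 6-bromo-4-(trimethylsilyl)indoline (9). This is the oxidation level the ring-forming step delivers. The forward reaction is a dehydrogenation that must be neutral enough to leave the C–Si bond alone.

**9 ⇒ 7 (N1–C(O)).** The free indoline comes from methyl 6-bromo-4-(trimethylsilyl)indoline-1-carboxylate (7). The carbamate must come off before the oxidation, because N-acylindolines dehydrogenate sluggishly. It must come off under base, because acid would threaten the aryl–silicon bond.

**7 ⇒ 5 (C3a–C7a and C4–C5, with N2 put back).** This is the key disconnection. Cutting these two bonds and reinserting an N=N unit between C7a and C5 turns the benzene ring into a pyridazine and the pyrroline ring into an open chain. The result is methyl N-(5-bromopyridazin-3-yl)-N-[4-(trimethylsilyl)but-3-yn-1-yl]carbamate (5).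

- The usual indole cuts at N1–C2, C2–C3 or N1–C7a would all require a benzene ring that already carries bromine meta to nitrogen on both sides plus an ortho carbon substituent, which is the hard pattern itself.
- Here two rings reduce to one commercial heteroaromatic ring and an acyclic tether.
- The forward step must be a thermal [4+2] addition of the alkyne across C3 and C6 of the diazine, followed by loss of N2, at a temperature the bromide, the carbamate and the alkynylsilane survive.

**5 ⇒ 3 + 4 (N–CH2).** The tether is detached at nitrogen, giving methyl (5-bromopyridazin-3-yl)carbamate (3) and 4-(trimethylsilyl)but-3-yn-1-ol (4). Cutting instead between nitrogen and the pyridazine carbon would call for a nucleophilic substitution on a dihalodiazine, where two halogen positions compete. Cutting at N–CH2 uses a stable alcohol and avoids a homopropargylic halide, which eliminates easily under base. The forward reaction must alkylate the exocyclic carbamate nitrogen and not the ring nitrogen or the oxygen.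

**3 ⇒ 1 + 2 (N–C(O)).** The carbamate is made from 5-bromopyridazin-3-amine (1) and methyl chloroformate (2). The methoxycarbonyl group earns its place three times: it acidifies the N–H for the alkylation, it ties up the amino lone pair so that the diazine stays electron-poor for the cycloaddition, and it protects the indoline nitrogen during the thermolysis.

## Roads not taken

**Alternative 1: a traceless C5 amino group directing bromine to C4 and C6.**

- Cut: the C4–Br and C6–Br bonds are traced back to 5-aminoindolin-2-one A1.
- Forward: two equivalents of NBS should brominate both positions ortho to the amino group and give 5-amino-4,6-dibromoindolin-2-one A2. Diazotisation and reduction with H3PO2 would remove the amine to give 4,6-dibromoindolin-2-one A3. The lactam would then be turned into the C2 bromide with POBr3, and C3 brominated last.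
- Merits: a very cheap starting material, the strongest available director aimed at the two right carbons, about five steps and no high-temperature operation.
- Weak points:
  - The C3 methylene of an oxindole is itself brominated by NBS through its enol.
  - C4 is the hindered one of the two ortho positions, and C7 is activated by the lactam nitrogen.
  - The electron-rich aminooxindole is prone to oxidation by the brominating agent.
  - The POBr3 conversion of oxindoles into 2-bromoindoles is capricious.
- Comparison: in step count and material cost this road is equal to or better than the chosen plan. What the chosen plan sets against it is that every benzenoid substituent is placed by connectivity rather than by a competition among C3, C4, C6 and C7, and that its one selectivity decision is taken at a carbon marked by silicon.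

**Alternative 2: closure of N1–C2 from a gem-dibromovinyl anilide with retention of one bromine.**

- Cut: the N1–C2 bond, leading back to N-[3,5-dibromo-2-(2,2-dibromovinyl)phenyl]-4-methylbenzenesulfonamide A5, itself derived from 2-amino-4,6-dibromobenzaldehyde A4 by sulfonylation and Ramirez olefination with CBr4 and PPh3.
- Forward: Cs2CO3, with or without CuI, lets the sulfonamide nitrogen displace one vinylic bromine and gives 2,4,6-tribromo-1-tosyl-1H-indole A6. C3 bromination and removal of the sulfonyl group would finish the synthesis.
- Merits: the C2 bromine arrives with the ring closure, the benzenoid bromines are preset, and the conditions are mild.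
- Weak points:
  - A4 is not a shelf compound, and making it poses the same meta,meta-dibromoaniline problem again, with an ortho formyl group added.
  - The copper variant may engage the aryl bromides.
  - C3 of an N-sulfonyl-2-bromoindole is deactivated.
  - The sulfonyl group must be removed without reductants, which would strip bromine.
- Comparison: the ring closure itself is gentler than a thermolysis at 230 °C and installs C2–Br more elegantly than a late electrophilic substitution. The sequence is nevertheless longer (five steps from A4, plus the preparation of A4) and it moves the real difficulty into the starting material. The chosen plan solves that difficulty in its key step from catalogue compounds.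

**Alternative 3: Hemetsberger nitrene insertion into the single free ortho C–H.**

- Cut: the N1–C7a bond. 2,4-Dibromobenzaldehyde A7 is condensed with methyl 2-azidoacetate A8 to give methyl (Z)-2-azido-3-(2,4-dibromophenyl)acrylate A9.
- Forward: thermolysis in xylene expels N2, and the vinyl nitrene inserts into the only ortho C–H to give methyl 4,6-dibromo-1H-indole-2-carboxylate A10. Saponification and decarboxylation would give 4,6-dibromo-1H-indole A11, and two equivalents of NBS would complete 13.
- Merits: a cheap commercial aldehyde that already holds both benzenoid bromines in the right places, an unambiguous ring closure, five steps, and a final dibromination on an indole free of silicon.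
- Weak points:
  - A8 and A9 are energetic azides.
  - The condensation of ortho-substituted aldehydes tends to be modest.
  - Two steps are spent removing a C2 carbon that the target replaces by bromine, and the decarboxylation is harsh for a dibromoarene.
- Comparison: for the single target 13 this road is at least as short as the chosen one and probably cheaper, and its regiochemistry is equally secure. The chosen plan has to set against it the absence of azides and of a high-temperature decarboxylation, and the fact that the arene is built from scratch. The C4 substituent thus enters as a silyl handle and the C6 substituent through the choice of diazine, which makes the route the more adaptable one for analogues.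

Key step: step 3

Remark on the chemistry: compounds 1, 2 and 4 are taken to be catalogue materials. The target has no stereocenter. The bridged intermediate 6 forms as a racemate whose two bridgeheads are locked by the bicycle.

## Route

Step 1
Reactants: 1 5-bromopyridazin-3-amine; 2 methyl chloroformate
Product: 3 methyl (5-bromopyridazin-3-yl)carbamate
Conditions: ClCO2Me (1.1 equiv), pyridine, 0 °C to rt
Reagents that add atoms: none
Why: Carbamate formation by acylation of a heteroaryl amine with a chloroformate; the exocyclic amino group gives the only stable neutral acyl product, pyridine takes up HCl, any doubly acylated material should revert to 3 on mild aqueous base work-up, and the C5 bromide is not displaced at this temperature.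

Step 2
Reactants: 3 methyl (5-bromopyridazin-3-yl)carbamate; 4 4-(trimethylsilyl)but-3-yn-1-ol
Product: 5 methyl N-(5-bromopyridazin-3-yl)-N-[4-(trimethylsilyl)but-3-yn-1-yl]carbamate
Conditions: PPh3, DIAD, THF, 0 °C to rt
Reagents that add atoms: none
Why: Mitsunobu reaction; the carbamate N–H, acidified by the methoxycarbonyl group and the electron-poor bromopyridazine, protonates the PPh3/DIAD betaine, and the anion displaces the alkoxyphosphonium ion of primary alcohol 4 by SN2 at the exocyclic nitrogen. The neutral conditions spare the alkynylsilane and avoid the elimination to an enyne that a homopropargylic halide would risk under base.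

Step 3
Reactants: 5 methyl N-(5-bromopyridazin-3-yl)-N-[4-(trimethylsilyl)but-3-yn-1-yl]carbamate
Product: 7 methyl 6-bromo-4-(trimethylsilyl)indoline-1-carboxylate, via bridged 2,3-diazabicyclo[2.2.2]octatriene adduct 6 (not isolated)
Conditions: 1,3,5-triisopropylbenzene (0.02 M), 230 °C, Ar
Reagents that add atoms: none
Why: Intramolecular inverse-electron-demand Diels–Alder reaction followed by retro-Diels–Alder loss of N2; the closest known reaction type is the thermal cyclisation of N-acyl-N-(but-3-ynyl)-3-aminopyridazines to N-acylindolines. The C3=C4–C5=C6 unit of the pyridazine is the 4π partner, its LUMO lowered by the ring nitrogens, by the acyl group that ties up the amino lone pair and by the C5 bromine, and the silylalkyne is the 2π partner. Suprafacial addition across C3 and C6 gives the bridged adduct 6, which expels N2 in an irreversible cycloreversion and leaves the aromatic ring. The five-membered ring closes in the cycloaddition itself by formation of C3a–C7a, the three-atom N–CH2–CH2 tether allowing only the fused, not a bridged, transition state. The six-membered carbocycle closes in the same event through C4–C5 and becomes benzenoid when N2 leaves. No stereocenter survives, since both bridgeheads of 6 are flattened on aromatisation. The selectivity required is regiochemical (silicon at C4, bromine at C6, hydrogen at C5 and C7): the tether can deliver only the internal alkyne carbon to C3 and the silylated terminus to C6, and the diazine substituents are carried over atom for atom. High dilution in an inert hydrocarbon suppresses bimolecular pathways, and the fully substituted carbamate, the aryl bromide and the alkynylsilane have no easy thermal decomposition channel at this temperature.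

Step 4
Reactants: 7 methyl 6-bromo-4-(trimethylsilyl)indoline-1-carboxylate
Product: 9 6-bromo-4-(trimethylsilyl)indoline, via potassium 6-bromo-4-(trimethylsilyl)indoline-1-carboxylate 8 (not isolated)
Conditions: KOH (5 equiv), MeOH/H2O (3:1), 85 °C, sealed vessel
Reagents that add atoms: none
Why: Alkaline hydrolysis of an N-aryl carbamate (acyl substitution, then decarboxylation of carbamate salt 8 on protonation by water). Hydroxide cannot displace the C6 bromide, which sits meta to nitrogen on an electron-rich ring, and an unactivated aryl–SiMe3 bond is stable to aqueous methanolic KOH; acidic deprotection is avoided because it would invite protodesilylation.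

Step 5
Reactants: 9 6-bromo-4-(trimethylsilyl)indoline
Product: 10 6-bromo-4-(trimethylsilyl)-1H-indole
Conditions: DDQ (1.05 equiv), toluene, 0 °C to rt
Reagents that add atoms: none
Why: DDQ dehydrogenation of an indoline to an indole; hydride abstraction from C2 next to the free nitrogen and loss of the C3 proton, driven by aromatisation of the pyrrole ring. The medium is neutral, so the C4–Si and C6–Br bonds should be untouched.

Step 6
Reactants: 10 6-bromo-4-(trimethylsilyl)-1H-indole
Product: 13 2,3,4,6-tetrabromo-1H-indole, via 3,6-dibromo-4-(trimethylsilyl)-1H-indole 11 (not isolated), via 2,3,6-tribromo-4-(trimethylsilyl)-1H-indole 12 (not isolated)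
Conditions: NBS (2.05 equiv), DMF, 0 °C, dark; then Br2 (1.05 equiv), 0 °C to rt
Reagents that add atoms: N-bromosuccinimide, O=C1CCC(=O)N1Br; bromine, BrBr
Why: Three electrophilic aromatic substitutions in one flask: NBS brominates the enamine-like C3 and then C2 (standard indole bromination, with succinimide and no HBr as co-product while the C4–Si bond is present), and Br2 then replaces silicon at C4 by ipso-bromodesilylation. Ipso attack should beat C5–H and C7–H because the cation at C3a is stabilised by the β-silicon effect and by conjugation with N1 through C2=C3, because peri strain between the C3 bromine and SiMe3 is released, and because C5 is flanked by bromine and silicon. Addition of bromine at C3 of 12 is reversible, whereas loss of the silyl group is not.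

## Compound list

1 | 5-bromopyridazin-3-amine | Nc1cc(Br)cnn1 | starting material
2 | methyl chloroformate | COC(=O)Cl | starting material
3 | methyl (5-bromopyridazin-3-yl)carbamate | COC(=O)Nc1cc(Br)cnn1 | intermediate
4 | 4-(trimethylsilyl)but-3-yn-1-ol | C[Si](C)(C)C#CCCO | starting material
5 | methyl N-(5-bromopyridazin-3-yl)-N-[4-(trimethylsilyl)but-3-yn-1-yl]carbamate | COC(=O)N(CCC#C[Si](C)(C)C)c1cc(Br)cnn1 | intermediate
6 | bridged [4+2] adduct: 2,3-diazabicyclo[2.2.2]octa-2,5,7-triene with the N-methoxycarbonyl nitrogen on bridgehead C1, Br on C5, SiMe3 on C8, and C7 tied back to that nitrogen through CH2CH2 (pyrrolidine fused at C1–C7); racemic | COC(=O)N1CCC2=C([Si](C)(C)C)C3N=NC12C=C3Br | intermediate (not isolated)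
7 | methyl 6-bromo-4-(trimethylsilyl)indoline-1-carboxylate | COC(=O)N1CCc2c1cc(Br)cc2[Si](C)(C)C | intermediate
8 | potassium 6-bromo-4-(trimethylsilyl)indoline-1-carboxylate | [K+].[O-]C(=O)N1CCc2c1cc(Br)cc2[Si](C)(C)C | intermediate (not isolated)
9 | 6-bromo-4-(trimethylsilyl)indoline | C[Si](C)(C)c1cc(Br)cc2NCCc12 | intermediate
10 | 6-bromo-4-(trimethylsilyl)-1H-indole | C[Si](C)(C)c1cc(Br)cc2[nH]ccc12 | intermediate
11 | 3,6-dibromo-4-(trimethylsilyl)-1H-indole | C[Si](C)(C)c1cc(Br)cc2[nH]cc(Br)c12 | intermediate (not isolated)
12 | 2,3,6-tribromo-4-(trimethylsilyl)-1H-indole | C[Si](C)(C)c1cc(Br)cc2[nH]c(Br)c(Br)c12 | intermediate (not isolated)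
13 | 2,3,4,6-tetrabromo-1H-indole | Brc1cc(Br)c2c(Br)c(Br)[nH]c2c1 | target

## Step count and risks

Total step count: 6. Longest linear sequence: 6 steps (1 → 3 → 5 → 7 → 9 → 10 → 13).

**Step 3 (key step).** The most likely failure is that the cycloaddition is too slow at a temperature the substrate tolerates. The silyl group adds bulk at the alkyne carbon that must bond to C6 of the diazine, so protodesilylation of the alkyne by trace water, trapping of the hindered carbamate in an unreactive rotamer, or slow charring could overtake ring formation.

The fallback replaces the carbamate by the more strongly electron-withdrawing trifluoroacetyl group, which lowers the diazine LUMO further and is removed under much milder conditions. It sets out again from 1. Trifluoroacetic anhydride in pyridine should give N-(5-bromopyridazin-3-yl)-2,2,2-trifluoroacetamide F1. Its acidic N–H is a good Mitsunobu partner for 4 (PPh3, DIAD, THF), giving N-(5-bromopyridazin-3-yl)-2,2,2-trifluoro-N-[4-(trimethylsilyl)but-3-yn-1-yl]acetamide F2. Thermolysis in 1,3,5-triisopropylbenzene, expected to need a lower temperature, passes through the bridged trifluoroacetyl adduct F3 to 1-[6-bromo-4-(trimethylsilyl)indolin-1-yl]-2,2,2-trifluoroethan-1-one F4. K2CO3 in methanol at rt then removes the acyl group, and the sequence comes back to the route at 9.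

**Step 6.** The most likely failure is diversion of the third bromine equivalent. Once C3 and C2 are filled, bromine may add at C3 again to give a 3H-indole that hydrolyses on work-up, or it may substitute C5–H or C7–H. The C4–Si bond may also be lost by protodesilylation under peri strain before bromine arrives.

The fallback exchanges silicon for bromine before the pyrrole double bond exists. It sets out from 7. Br2 in CH2Cl2 at −78 to 0 °C should effect ipso-bromodesilylation to methyl 4,6-dibromoindoline-1-carboxylate F5. Here C5 is para to the carbamate nitrogen, so C–H bromination is a real competitor, tempered only by the bromine and silicon that flank C5. KOH in aqueous methanol then gives, through potassium 4,6-dibromoindoline-1-carboxylate F6, 4,6-dibromoindoline F7, and DDQ in toluene gives 4,6-dibromo-1H-indole F8. NBS (2 equiv) in DMF brominates C3, forming 3,4,6-tribromo-1H-indole F9 in the flask, and then C2, so that the sequence comes back at 13.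

**Step 2.** The most likely failure is incomplete or misdirected alkylation. The carbamate N–H may be too weakly acidic to turn over the betaine, or the ambident anion may react at ring nitrogen N2 or at oxygen.

The fallback gives up the redox condensation for an alkylation with a preformed electrophile. Alcohol 4 is converted with I2, PPh3 and imidazole in CH2Cl2 (Appel reaction) into (4-iodobut-1-yn-1-yl)trimethylsilane F10. The cesium salt of 3 (Cs2CO3, DMF, 40 °C) is alkylated with it; the soft, weakly basic carbamate anion should favour substitution over E2 elimination. The sequence sets out from 3 and 4 and comes back at 5.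

## Further compounds

F1 | step 3 | N-(5-bromopyridazin-3-yl)-2,2,2-trifluoroacetamide | O=C(Nc1cc(Br)cnn1)C(F)(F)F
F2 | step 3 | N-(5-bromopyridazin-3-yl)-2,2,2-trifluoro-N-[4-(trimethylsilyl)but-3-yn-1-yl]acetamide | O=C(N(CCC#C[Si](C)(C)C)c1cc(Br)cnn1)C(F)(F)F
F3 | step 3 | bridged [4+2] adduct, N-trifluoroacetyl analogue of 6 (racemic) | O=C(N1CCC2=C([Si](C)(C)C)C3N=NC12C=C3Br)C(F)(F)F
F4 | step 3 | 1-[6-bromo-4-(trimethylsilyl)indolin-1-yl]-2,2,2-trifluoroethan-1-one | O=C(N1CCc2c1cc(Br)cc2[Si](C)(C)C)C(F)(F)F
F5 | step 6 | methyl 4,6-dibromoindoline-1-carboxylate | COC(=O)N1CCc2c(Br)cc(Br)cc21
F6 | step 6 | potassium 4,6-dibromoindoline-1-carboxylate | [K+].[O-]C(=O)N1CCc2c(Br)cc(Br)cc21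
F7 | step 6 | 4,6-dibromoindoline | Brc1cc(Br)c2CCNc2c1
F8 | step 6 | 4,6-dibromo-1H-indole | Brc1cc(Br)c2cc[nH]c2c1
F9 | step 6 | 3,4,6-tribromo-1H-indole | Brc1cc(Br)c2c(Br)c[nH]c2c1
F10 | step 2 | (4-iodobut-1-yn-1-yl)trimethylsilane | C[Si](C)(C)C#CCCI
A1 | alternative 1 | 5-aminoindolin-2-one | Nc1ccc2NC(=O)Cc2c1
A2 | alternative 1 | 5-amino-4,6-dibromoindolin-2-one | Nc1c(Br)cc2NC(=O)Cc2c1Br
A3 | alternative 1 | 4,6-dibromoindolin-2-one | O=C1Cc2c(Br)cc(Br)cc2N1
A4 | alternative 2 | 2-amino-4,6-dibromobenzaldehyde | Nc1cc(Br)cc(Br)c1C=O
A5 | alternative 2 | N-[3,5-dibromo-2-(2,2-dibromovinyl)phenyl]-4-methylbenzenesulfonamide | Cc1ccc(cc1)S(=O)(=O)Nc1cc(Br)cc(Br)c1C=C(Br)Br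
A6 | alternative 2 | 2,4,6-tribromo-1-tosyl-1H-indole | Cc1ccc(cc1)S(=O)(=O)n1c(Br)cc2c(Br)cc(Br)cc21
A7 | alternative 3 | 2,4-dibromobenzaldehyde | O=Cc1ccc(Br)cc1Br
A8 | alternative 3 | methyl 2-azidoacetate | COC(=O)CN=[N+]=[N-]
A9 | alternative 3 | methyl (Z)-2-azido-3-(2,4-dibromophenyl)acrylate | COC(=O)/C(N=[N+]=[N-])=C/c1ccc(Br)cc1Br
A10 | alternative 3 | methyl 4,6-dibromo-1H-indole-2-carboxylate | COC(=O)c1cc2c(Br)cc(Br)cc2[nH]1
A11 | alternative 3 | 4,6-dibromo-1H-indole | Brc1cc(Br)c2cc[nH]c2c1
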